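All constants are those of an exercise; no experiment stands behind them.

D comes from J, Z and G together, while J can also leave as J2.

    X ⇌ Z, rate k1*(csat - [Z]) (k1 = 4.60 /s, csat = 6.3 mM)
    2 J → J2 (k2 = 7.18 /M/s)
    J → E (k3 = 5.84 × 10⁻⁵ /s)
    J + Z + G → G + D (k4 = 45200 /M²/s)

J 0.10 M; X 6.3 mM (held); G 19 mM; time 15 s

- D at 15 s, in percent of the J charged
- the change that raises the amount of D at 15 s, in percent of the J charged most ("none" if none brings more than 2 percentage points) (dusk / midnight / dawn / none)
- amount of D at 15 s, in percent of the J charged, after dusk

- dusk: doubling the transfer coefficient of step 1, all else as stated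
- midnight: doubling the amount of G, all else as stated
- dawn: doubling the saturation concentration of X, all else as stated

- percentages count the J that a species holds: one J2 counts as two
- a doubled species enters its step squared and goes two at a time
- at the start none of Z is dissolved
- run time (flask): 15 s

Follow the fraction of J left, not the D made. Hold cG at its charge, since G comes back from the D step. Take Z as steady, because at the charge it adjusts in 0.0111 s, shorter than J's dimer half-life at the charge, 0.696 s. Drop E: J's half-life by that step alone is 200 min.

The D step then takes J at S·cJ/(cJ + h), with S the transfer ceiling, 0.0290 M/s, and h = 5.36 mM. Define the crossover concentration c*, 44.9 mM, as the cJ at which dimerisation loses J at rate S. D's share of the J lost, the instantaneous selectivity, is 1/(1 + cJ(cJ + h)/(c*·c*)). Time has left the formula. The ceiling could deliver 435% of the charge by 15 s into a solution kept empty, more than the charge, so take J as consumed by then and y as the mean share while the fraction left falls to zero.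

Reckon it two ways. First, cut sharply at c*: J above it goes to J2, J below it to D, giving 44.9%. Second, average the share:

| cJ | D's share |
|---|---|
| 100 mM | 16.1% |
| 75.0 mM | 25.1% |
| 50.0 mM | 42.2% |
| 25.0 mM | 72.7% |
| 0 mM | 100% |

Simpson's rule gives 49.3%, more than the cut. The cut cheats: its rows would read nothing above c* and everything below, and the table reads otherwise. Commit to the average.

Dusk doubles c*·c* and h, giving 60.2%. Dawn doubles c*·c* and keeps h, giving 62.0%, more. Midnight halves h and leaves c*, giving 50.3%, less than dusk.

The forecast calls this “a pure branching split between D and J2”. It gives y 49.5% (47% to 52%), best dawn, yb 60.2% (57.5% to 63%), so its y stands above mine.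

The flask gives y 48.7%, best dawn and yb 59.4%. Dawn adds 12 percentage points, dusk 11 points, midnight 1.3 points. Now lower the charge with c* unchanged, in the neighbouring flask at 0.040 M of J. There the charge stands at 0.891 of c*, against 2.23 in the flask, and the same averaging gives 78.9%. The neighbouring flask stood at 0% J after 15.0 s, with J2 22.5% and D 77.5%.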